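One minute is the wrong clock for the target here, so I count in target lifetimes.

| setting | Thursday's | Wednesday's | Sunday's | south | west | north-west | south-west |
|---|---|---|---|---|---|---|---|
| substrate | 10 mM | 5 mM | 7.5 mM | 10 mM | 10 mM | 10 mM (fed, over 6.0 min) | 10 mM (fed, over 1.5 min) |
| coupling partner | 20 mM | 20 mM | 20 mM | 20.0 mM (fed, over 6.0 min) | 20.0 mM (fed, over 6.0 min) | 20.0 mM | 20.0 mM |
| temperature | 65 °C | 76 °C | 65 °C |  | 70 °C | 70 °C | 70 °C |
| remark | run made earlier | run made earlier | run made earlier | the addition at 30 °C, then warmed to 70 °C; the feed brings no volume worth counting | all else is in the flask from the start; the feed brings no volume worth counting | all else is in the flask from the start; the feed brings no volume worth counting | all else is in the flask from the start; the feed brings no volume worth counting |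
| time |  |  |  | 8.0 min | 8.0 min | 8.0 min | 8.0 min |

| run | time / min | target / % | side product / % |
|---|---|---|---|
| Thursday's | 0.833 | 12.1 | 10.0 |
| Thursday's | 1.50 | 16.0 | 23.3 |
| Thursday's | 2.50 | 17.1 | 38.8 |
| Thursday's | 3.00 | 16.5 | 45.7 |
| Thursday's | 4.00 | 15.6 | 56.1 |
| Thursday's | 5.00 | 14.6 | 63.8 |
| Wednesday's | 1.33 | 16.8 | 19.6 |
| Wednesday's | 2.50 | 18.1 | 38.9 |
| Wednesday's | 4.00 | 17.3 | 55.3 |
| Wednesday's | 5.00 | 16.9 | 64.1 |
| Wednesday's | 6.00 | 16.5 | 68.6 |
| Wednesday's | 8.00 | 14.9 | 74.8 |
| Sunday's | 0.667 | 10.5 | 5.1 |
| Sunday's | 1.00 | 13.4 | 10.0 |
| Sunday's | 2.00 | 17.3 | 24.5 |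
| Sunday's | 3.00 | 19.0 | 37.9 |
| Sunday's | 5.00 | 18.1 | 55.2 |
| Sunday's | 8.00 | 15.6 | 69.9 |

(standard deviation of a reading: 0.5 percentage points)

- in percentages every species weighs as the substrate in it: one side product counts as two
- the numbers in the tables scatter with a standard deviation of 0.5 percentage points

* the flask that comes out highest in share of target in target plus side product, or "all alike" when all lie within 1.5 percentage points (south / west / north-west / south-west / all alike)
* share of target in target plus side product at the end, south
* share of target in target plus side product at the end, west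
* share of target in target plus side product at the end, north-west
* share of target in target plus side product at the end, south-west

1. Substrate is the limiting reagent, 10 mM against 20.0 mM of coupling partner. In its balance the side reaction takes one substrate and one target at the rate k[S][T], with k the side constant, [S] the substrate concentration and [T] the target concentration, so the loss per target is k[S], which shrinks as substrate is used.

2. Thursday's readings from 2.50 min to 4.00 min give k = 97.4 M⁻¹ min⁻¹ at 65 °C. Wednesday's over the same times give 175 M⁻¹ min⁻¹ at 76 °C. For 70 °C I take their geometric mean, 131 M⁻¹ min⁻¹.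

3. My number is the wear number D: k times the substrate charged times the minutes it stands warm, which counts target lifetimes at full charge. For west, with substrate in from the start, D = 10.5.

4. Test on the runs, as D against share of target in target plus side product: Sunday at 5.00 min, 3.65 and 24.7%; Thursday at 5.00 min, 4.87 and 18.6%; Wednesday at 8.00 min, 7.02 and 16.6%. The share falls as D rises, but each run started with coupling partner at 20 mM, so this test doesn't reach a fed coupling partner.

5. I count fed substrate from the middle of its feed, and south's cold stretch as nothing. That gives north-west 6.54, south-west 9.48 and south 2.62, the lowest. I expect south near Sunday's share, north-west near Wednesday's, and south-west and west below that.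

6. The forecast gives south as highest: south 21.5%, west 12.4%, north-west 9.6%, south-west 8.6%. Its ground is “Cold addition favours coupling over side reaction, so south wins”. My north-west stands higher than its figure.

7. The flasks give south 23.5%, west 11.8%, north-west 16.4%, south-west 12.2%, so south is highest.

    substrate + target → side product (k = 130 M⁻¹ min⁻¹, Ea = 57.0 kJ mol⁻¹)
    substrate + coupling partner → target, rate k2*[substrate]^1.5*[coupling partner]^0.5 (k = 22.0 M⁻¹ min⁻¹, Ea = 39.0 kJ mol⁻¹)
    coupling partner → decomposition product (k = 4.80 × 10⁻⁴ min⁻¹, Ea = 122 kJ mol⁻¹)
    (constants at 70 °C)

South's share of 23.5% goes with its side product, 6.12% at 6.00 min and 49.6% at 8.00 min. A neighbour of south, charged with 2.5 mM of substrate, has D = 0.654, lower than south's, and it ends at a share of 56.2%.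

The readings are simulated from invented constants, and the scatter is random.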